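The route rests on cutting the aryl ether bond O1–C8a of ring C. C8a of ring A lies ortho to the C4 carbonyl and meta to the oxygens on C5 and C7, so a C8a–F/C4a/C4=O array behaves as a vinylogous acyl fluoride. In one flask ethyl formate delivers C2 and O1 to an achiral fluoroacetophenone, and the formyl enolate oxygen closes ring C at C8a, giving a chromone. The precursor carries a 1,1-dimethylallyl ether on the future O5. This group keeps that oxygen neutral during ring closure and later becomes the C6 prenyl group by Claisen rearrangement. C2 is set afterwards by rhodium-catalysed asymmetric 1,4-arylation.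

Key step: step 4

Atom labels follow flavanone numbering (O1, C2, C3, C4 = carbonyl, C4a, C5–C8, C8a). Ring A is the fused benzene ring, ring C the pyranone ring and ring B the trimethoxyphenyl ring.
Assumption: the (S)-configured biaryl bisphosphine is taken to deliver the aryl group to the face that gives (2S), the same spatial sense that (S)-BINAP shows with 2-cyclohexenone; if the sense proves opposite, the (R)-ligand is used.

Step 1
Reactants: 1 1-fluoro-3,5-dimethoxybenzene
Product: 3 1-(2-fluoro-6-hydroxy-4-methoxyphenyl)ethanone, via dimethoxy ketone 2 (not isolated)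
Conditions: AcCl (1.2 equiv), AlCl3 (3 equiv), CH2Cl2, 0 °C to reflux; ice/aq. HCl
Reagents that add atoms: acetyl chloride, CC(=O)Cl
Why: Friedel–Crafts acylation should go to the carbon between F and OMe (para to the other OMe and less hindered than the carbon between the two OMe groups), and excess AlCl3 chelated to the new ketone then cleaves only the ortho methyl ether (chelation-controlled demethylation).

Step 2
Reactants: 4 2-methylbut-3-en-2-ol
Product: 6 tert-butyl (2-methylbut-3-en-2-yl) carbonate, via lithium alkoxide 5 (not isolated)
Conditions: n-BuLi (1.05 equiv), THF, −78 °C; Boc2O, −78 °C to rt; H2O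
Reagents that add atoms: di-tert-butyl dicarbonate, CC(C)(C)OC(=O)OC(=O)OC(C)(C)C
Why: O-acylation of the tertiary lithium alkoxide with the dicarbonate (mixed carbonate formation) is driven by loss of CO2 and tert-butoxide.

Step 3
Reactants: 3 1-(2-fluoro-6-hydroxy-4-methoxyphenyl)ethanone; 6 tert-butyl (2-methylbut-3-en-2-yl) carbonate
Product: 7 1-[2-fluoro-4-methoxy-6-(2-methylbut-3-en-2-yloxy)phenyl]ethanone
Conditions: Pd(PPh3)4 (3 mol %), THF, 0–5 °C
Reagents that add atoms: none
Why: Tsuji–Trost allylic etherification, in which zerovalent palladium ionises 6 with loss of CO2, the released tert-butoxide deprotonates the phenol, and the phenoxide attacks the more substituted terminus of the 1,1-dimethyl-π-allyl palladium cation under kinetic control at low temperature to give the tertiary ether.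

Step 4
Reactants: 7 1-[2-fluoro-4-methoxy-6-(2-methylbut-3-en-2-yloxy)phenyl]ethanone
Product: 9 7-methoxy-5-(2-methylbut-3-en-2-yloxy)-4H-chromen-4-one, via potassium formyl enolate 8 (not isolated)
Conditions: t-BuOK (1.05 equiv), HCO2Et (3 equiv), THF, 0 °C to rt; then dilution with DMSO, 55 °C; pH 7 buffer
Reagents that add atoms: ethyl formate, CCOC=O
Why: Crossed Claisen condensation of the potassium enolate of 7 with ethyl formate gives the equilibrating (Z)-formyl enolate 8, whose terminal oxygen (the future O1) adds to C8a while the charge is relayed through C4a into the C4 carbonyl (a Meisenheimer adduct, equally describable as an oxa-6π closure of the O1=C2–C3=C4–C4a=C8a array), and loss of fluoride restores ring A. The closest known reaction type is the transition-metal-free intramolecular O-arylation of 1-(2-haloaryl)-1,3-dicarbonyl enolates to chromones and flavones. Ring C closes by a 6-endo-trig addition–elimination, since the C8a=C4a bond that takes up the charge lies inside the new ring. No stereocentre is formed, so nothing can be scrambled at this stage. The step needs O- rather than C-attack, substitution at C8a only and survival of the allyl ether: attack by C3 would give a four-membered ring, fluoride is the only leaving group ortho to C4=O and sits meta to both donor oxygens, the single equivalent of base is consumed so that no free alkoxide remains, and the bath stays well below the onset of the [3,3] shift. The 1,1-dimethylallyl group keeps O5 neutral, whereas a free phenoxide there would switch the substitution off.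

Step 5
Reactants: 9 7-methoxy-5-(2-methylbut-3-en-2-yloxy)-4H-chromen-4-one; 10 3,4,5-trimethoxyphenylboronic acid
Product: 11 (2S)-7-methoxy-5-(2-methylbut-3-en-2-yloxy)-2-(3,4,5-trimethoxyphenyl)-2,3-dihydrochromen-4-one
Conditions: [Rh(OH)(cod)]2 (2.5 mol %), (S)-MeO-F12-BIPHEP [(S)-2,2'-bis(bis(3,4,5-trifluorophenyl)phosphino)-6,6'-dimethoxybiphenyl] (5.5 mol %), 10 (2.5 equiv), toluene/H2O 10:1, 30 °C
Reagents that add atoms: none
Why: Hayashi–Miyaura asymmetric 1,4-addition, in which the aryl complex of monovalent rhodium formed by transmetalation inserts the C2=C3 bond from the face left open by the (S)-bisphosphine and so sets C2 as S, while fast hydrolysis of the oxa-π-allyl rhodium enolate by water forestalls β-aryloxide elimination.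

Step 6
Reactants: 11 (2S)-7-methoxy-5-(2-methylbut-3-en-2-yloxy)-2-(3,4,5-trimethoxyphenyl)-2,3-dihydrochromen-4-one
Product: 13 artoflavanone [(2S)-5-hydroxy-7-methoxy-6-(3-methylbut-2-enyl)-2-(3,4,5-trimethoxyphenyl)-2,3-dihydrochromen-4-one], via ortho-dienone 12 (not isolated)
Conditions: toluene (degassed, base- and acid-free), 110 °C, sealed tube
Reagents that add atoms: none
Why: Aromatic Claisen rearrangement, in which the [3,3] shift from O5 can only reach C6 (C4a is blocked), inverts the allyl unit so that the tertiary ether emerges as the linear prenyl group, and is completed by enolisation of 12 to the chelated C5 phenol, the neutral aprotic medium leaving C2 untouched.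

Compound list
1 | 1-fluoro-3,5-dimethoxybenzene | COc1cc(F)cc(OC)c1 | starting material
2 | 1-(2-fluoro-4,6-dimethoxyphenyl)ethanone | CC(=O)c1c(F)cc(OC)cc1OC | intermediate
3 | 1-(2-fluoro-6-hydroxy-4-methoxyphenyl)ethanone | CC(=O)c1c(F)cc(OC)cc1O | intermediate
4 | 2-methylbut-3-en-2-ol | C=CC(C)(C)O | starting material
5 | lithium 2-methylbut-3-en-2-olate | [Li+].[O-]C(C)(C)C=C | intermediate
6 | tert-butyl (2-methylbut-3-en-2-yl) carbonate | C=CC(C)(C)OC(=O)OC(C)(C)C | intermediate
7 | 1-[2-fluoro-4-methoxy-6-(2-methylbut-3-en-2-yloxy)phenyl]ethanone | CC(=O)c1c(F)cc(OC)cc1OC(C)(C)C=C | intermediate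
8 | potassium (Z)-3-[2-fluoro-4-methoxy-6-(2-methylbut-3-en-2-yloxy)phenyl]-3-oxoprop-1-en-1-olate | [K+].[O-]/C=C\C(=O)c1c(F)cc(OC)cc1OC(C)(C)C=C | intermediate
9 | 7-methoxy-5-(2-methylbut-3-en-2-yloxy)-4H-chromen-4-one | COc1cc2occc(=O)c2c(OC(C)(C)C=C)c1 | intermediate
10 | 3,4,5-trimethoxyphenylboronic acid | COc1cc(B(O)O)cc(OC)c1OC | starting material
11 | (2S)-7-methoxy-5-(2-methylbut-3-en-2-yloxy)-2-(3,4,5-trimethoxyphenyl)-2,3-dihydrochromen-4-one | COc1cc2c(c(OC(C)(C)C=C)c1)C(=O)C[C@@H](c1cc(OC)c(OC)c(OC)c1)O2 | intermediate
12 | (2S)-7-methoxy-6-(3-methylbut-2-enyl)-2-(3,4,5-trimethoxyphenyl)-2,3-dihydro-6H-chromene-4,5-dione (ortho-dienone, C6 undefined) | COC1=CC2=C(C(=O)C1CC=C(C)C)C(=O)C[C@@H](c1cc(OC)c(OC)c(OC)c1)O2 | intermediate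
13 | artoflavanone, (2S)-5-hydroxy-7-methoxy-6-(3-methylbut-2-enyl)-2-(3,4,5-trimethoxyphenyl)-2,3-dihydrochromen-4-one | COc1cc2c(c(O)c1CC=C(C)C)C(=O)C[C@@H](c1cc(OC)c(OC)c(OC)c1)O2 | target

Total step count: 6. Longest linear sequence: 5 (steps 1, 3, 4, 5, 6).

Steps most likely to fail

Step 4. The stabilised enolate oxygen may attack the donor-substituted ring A too slowly at temperatures that the tertiary allyl ether tolerates. A premature [3,3] shift to a phenoxide, which switches the substitution off, would then overtake ring closure. The fallback closes the ring before the heat-sensitive group exists.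
- It sets out from 2, isolated by running step 1 with 1.1 equiv of AlCl3 at 0 °C.
- The same formylation and ring closure (t-BuOK, HCO2Et, THF; then DMSO, 100–120 °C) should give 5,7-dimethoxy-4H-chromen-4-one F1.
- BCl3 (CH2Cl2, −78 to 0 °C) should cleave only the C5 methyl ether held next to C4=O, giving 5-hydroxy-7-methoxy-4H-chromen-4-one F2.
- Allylic etherification of F2 with 6 (Pd(PPh3)4, THF, 0 °C) comes back to the route at 9.

Step 5. Insertion into the electron-rich 5,7-dioxygenated chromone may be slow. Protodeboronation could then take over, as could carbometalation of the terminal alkene followed by β-aryloxide elimination, or ring opening of the rhodium enolate with erosion of enantiomeric purity. The fallback removes the allyl ether and weakens the C5 oxygen donor before the arylation.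
- It sets out from 9, and heating (toluene, 120 °C) should give 5-hydroxy-7-methoxy-6-(3-methylbut-2-enyl)-4H-chromen-4-one F3.
- Acetylation (Ac2O, pyridine, DMAP, rt) should give 7-methoxy-6-(3-methylbut-2-enyl)-4-oxo-4H-chromen-5-yl acetate F4, a more electrophilic acceptor without an acidic proton or a terminal alkene.
- The rhodium-catalysed arylation of step 5 with 10 should give (2S)-7-methoxy-6-(3-methylbut-2-enyl)-4-oxo-2-(3,4,5-trimethoxyphenyl)-2,3-dihydrochromen-5-yl acetate F5.
- A lipase (serine hydrolase class; n-BuOH, MTBE, 30 °C) transfers the acetyl group under neutral conditions and comes back to the route at 13.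

Step 3. Zerovalent palladium may re-ionise the tertiary ether and let it leak to the linear prenyl ether, which would give the wrong allyl regiochemistry after the Claisen step. The hydrogen-bonded phenol may also attack sluggishly. The fallback builds the tertiary ether by substitution at a propargylic centre, with no π-allyl intermediate.
- It sets out from 3, and 3-chloro-3-methylbut-1-yne, CuCl2 (1 mol %) and DBU in MeCN at 0 °C should give 1-[2-fluoro-4-methoxy-6-(2-methylbut-3-yn-2-yloxy)phenyl]ethanone F6.
- Semihydrogenation (H2, 1 atm, Pd/CaCO3 poisoned with Pb(OAc)2, quinoline, EtOAc) comes back to the route at 7.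

Further compounds
F1 | step 4 | 5,7-dimethoxy-4H-chromen-4-one | COc1cc(OC)c2c(c1)occc2=O
F2 | step 4 | 5-hydroxy-7-methoxy-4H-chromen-4-one | COc1cc(O)c2c(c1)occc2=O
F3 | step 5 | 5-hydroxy-7-methoxy-6-(3-methylbut-2-enyl)-4H-chromen-4-one | COc1cc2occc(=O)c2c(O)c1CC=C(C)C
F4 | step 5 | 7-methoxy-6-(3-methylbut-2-enyl)-4-oxo-4H-chromen-5-yl acetate | COc1cc2occc(=O)c2c(OC(C)=O)c1CC=C(C)C
F5 | step 5 | (2S)-7-methoxy-6-(3-methylbut-2-enyl)-4-oxo-2-(3,4,5-trimethoxyphenyl)-2,3-dihydrochromen-5-yl acetate | COc1cc2c(c(OC(C)=O)c1CC=C(C)C)C(=O)C[C@@H](c1cc(OC)c(OC)c(OC)c1)O2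
F6 | step 3 | 1-[2-fluoro-4-methoxy-6-(2-methylbut-3-yn-2-yloxy)phenyl]ethanone | CC(=O)c1c(F)cc(OC)cc1OC(C)(C)C#C
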